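The numbers in the tables stem from a simulated flask with constants of no real substance, and the scatter is random.

Violet holds 15% starting material at 10.0 h and 15% at 12.0 h, though 1.5 equiv of reagent was charged. Suppose the reagent decomposes.

| flask | starting material | reagent in the second phase | protic impurity | remark | time | volume of the second phase over the first |
|---|---|---|---|---|---|---|
| violet | 0.070 M | 1.5 equiv | 2.5 mM | run made earlier |  |  |
| ochre | 0.11 M | 1.5 equiv | 2.5 mM | run made earlier |  |  |
| flask | 0.050 M | 1.50 equiv | 2.50 mM |  | 15 h | 0.25 |

- violet (time / h: target / %, starting material / %): 3.00: 57, 36; 6.00: 72, 23; 10.0: 72, 15; 12.0: 77, 15
- ochre (time / h: target / %, starting material / %): 1.50: 44, 50; 4.00: 74, 22; 8.00: 83, 13; 12.0: 82, 7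

(each reading ± 1.5 percentage points)

- target at 15 h, in percent of the starting material charged
- part of the starting material charged that has reacted at 15 h

- in the second phase: reagent in the second phase; everything else is in the first
- charges count per volume of the first phase; a concentration in a rate is the amount of a species over the volume of its own phase; every rate counts per litre of the first phase
- the numbers in the tables scatter with a standard deviation of 1.5 percentage points
- steps thought possible: starting material + protic impurity -> quenched substrate; starting material + reagent in the reaction phase -> target; reagent in the reaction phase <-> reagent in the second phase; target <-> isomer of the product; reagent in the reaction phase -> decomposed reagent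
- the earlier runs hold the two phases in the same ratio of volumes as the flask asked about

Work with the fraction left. Take the loss of starting material and the making of decomposed reagent as both first order in [reagent in the reaction phase], so starting material falls pseudo-first-order against the same exposure. Then ln(reactive share over share left), divided by [decomposed reagent], stays constant. Call it the reach. The reactive share is the charge less the protic impurity, assumed to take its own charge of starting material. [decomposed reagent] is the charged reagent less what starting material took, assuming the reagent is spent.

The last readings give 38.8 M⁻¹ for violet and 40.4 M⁻¹ for ochre. Carry the mean, 39.6 M⁻¹, as the reach.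

Solve the flask by passes. Violet's share left as a trial returns 23.8%, and that returns 20.0%. Their mean returns 20.7%. Commit to that share left, so 79.3% reacted.

Subtract the quenched share and the mean unaccounted gap of the last readings, 6.58%: target 67.7%.

The weak link is the averaged reach. Repeat the last pass with each run's own: 21.9% and 20.5%, a spread of 1.4 percentage points against a scatter of 1.5 points.

The forecast, stepping by hand and noting that “the reagent dies off relatively sooner”, says 70% and 80%, against 67.7% and 79.3% reckoned here.

The flask gives 68.2% and 80.2%.

    starting material + protic impurity → quenched substrate (k = 32.0 M⁻¹ h⁻¹)
    starting material + reagent in the reaction phase → target (k = 12.0 M⁻¹ h⁻¹)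
    reagent in the reaction phase ⇌ reagent in the second phase, rate k3*([reagent in the reaction phase] - [reagent in the second phase]/K3) per volume of the first phase (partition coefficient = 2.60, kL = 0.570 h⁻¹)
    target ⇌ isomer of the product (K = 1.10, k = 0.00860 h⁻¹)
    reagent in the reaction phase → decomposed reagent (k = 0.270 h⁻¹)

Is the flask at rest? At 15.0 h, the second phase of the flask still holds 1.41% of its charged reagent, and the flask's reach, taken on the [decomposed reagent] standing then, reads 44.7 M⁻¹. At 150 h, taken the same way, it reads 44.7 M⁻¹, and reacted starting material gains 1.4 points. Target does not hold: by 150 h it drops to 40.1% as isomer of the product climbs from 7.01% to 36.5%; the forward step to the isomer alone gives target a half-life of 81 h, longer than the asked time.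

At 0.030 M of starting material, passes of the same kind with the carried reach, tried first on the share committed to above, give 31.0% left. That flask gives 30% left and 56.2% target.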